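**Retrosynthetic overview**

- The strategy rests on one feature of the single six-membered carbocycle: the quaternary carbinol C4 lies between the enone carbon C3 and the methylene C5, and the carbinol C6 sits next to the ketone C1. A 2-alkylacrolein (C4, C5) and a 1,3,4-trioxygenated butadiene (C6, C1, C2, C3) leave exactly this pattern.
- Late disconnections: Z-alkene from the alkyne (semihydrogenation); C4–OH from C4–CHO (Baeyer–Villiger, retention); C6–OH from C6–OAc.
- The only ring is closed in one enantioselective [4+2] step that forms C3–C4 and C5–C6; acid then unveils the enone.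
- The enal comes from 11-bromoundecan-1-ol and oct-1-yne (3 steps), the diene from 1-methoxy-3-(trimethylsilyloxy)butadiene (2 steps).

Key step: step 6

Assumption: the facial sense of the catalyst is assigned from the formyl C–H···O binding model of 2-substituted acroleins (s-trans enal lying over the catalyst phenyl group), on which the oxazaborolidinium derived from (R)-diphenylprolinol exposes the enal face that leads to 4R; the C6 oxygen is carried as acetate and the enol ether as tert-butyldimethylsilyl.

**Route**

Step 1
Reactants: 1 11-bromoundecan-1-ol; 2 oct-1-yne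
Product: 4 nonadec-12-yn-1-ol, via oct-1-ynyllithium 3 (not isolated)
Conditions: 2 (2.3 equiv), n-BuLi (2.2 equiv), THF, −78 → 0 °C; DMPU, then 1, 0 °C → rt; H2O
Reagents that add atoms: none
Why: Acetylide SN2 alkylation, in which the first equivalent of 3 deprotonates the hydroxyl, the lithium alkoxide is a poor nucleophile, and the second equivalent displaces the primary bromide in the dipolar cosolvent.

Step 2
Reactants: 4 nonadec-12-yn-1-ol
Product: 5 nonadec-12-ynal
Conditions: TEMPO (10 mol%), PhI(OAc)2 (1.1 equiv), CH2Cl2, rt
Reagents that add atoms: none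
Why: Oxoammonium (TEMPO)-mediated oxidation of a primary alcohol should stop at the aldehyde under anhydrous conditions and leave the internal alkyne untouched.

Step 3
Reactants: 5 nonadec-12-ynal
Product: 6 2-methylidenenonadec-12-ynal
Conditions: 37% aq. CH2O, pyrrolidine (10 mol%), EtCO2H (10 mol%), i-PrOH, 45 °C
Reagents that add atoms: formaldehyde, C=O
Why: Amine/acid-catalysed Mannich condensation with formaldehyde followed by loss of the amine (organocatalytic α-methylenation) is general for unbranched aldehydes and should give the 2-alkylacrolein with the alkyne intact.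

Step 4
Reactants: 7 (E)-1-methoxy-3-(trimethylsilyloxy)buta-1,3-diene
Product: 8 (E)-4-methoxy-2-oxobut-3-en-1-yl acetate
Conditions: Pb(OAc)4 (1.05 equiv), CH2Cl2, −20 → 0 °C
Reagents that add atoms: lead tetraacetate, CC(=O)O[Pb](OC(C)=O)(OC(C)=O)OC(C)=O
Why: Rubottom-type lead tetraacetate oxidation of a silyl enol ether, in which the electrophile attacks the terminal CH2 of the 2-silyloxy diene and acetate is delivered to that carbon with loss of the silyl group, while the vinylogous ester is left intact.

Step 5
Reactants: 8 (E)-4-methoxy-2-oxobut-3-en-1-yl acetate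
Product: 9 (1Z,3E)-2-(tert-butyldimethylsilyloxy)-4-methoxybuta-1,3-dien-1-yl acetate
Conditions: TBSOTf (1.2 equiv), Et3N (2 equiv), Et2O, 0 °C → rt
Reagents that add atoms: tert-butyldimethylsilyl trifluoromethanesulfonate, CC(C)(C)[Si](C)(C)OS(=O)(=O)C(F)(F)F
Why: Soft enolisation (silyl triflate/tertiary amine) silylates the ketone oxygen and removes a proton from the only enolisable position, and the geometry with acetoxy cis to silyloxy (1Z, acetoxy outward on the s-cis diene) should prevail because it avoids allylic strain with the methoxyvinyl arm.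

Step 6
Reactants: 6 2-methylidenenonadec-12-ynal; 9 (1Z,3E)-2-(tert-butyldimethylsilyloxy)-4-methoxybuta-1,3-dien-1-yl acetate
Product: 11 (4R,6S)-6-acetoxy-4-formyl-4-(heptadec-10-yn-1-yl)cyclohex-2-en-1-one, via silyl enol ether cycloadduct 10 (not isolated)
Conditions: (R)-1-(2-methylphenyl)-3,3-diphenyltetrahydro-1H,3H-pyrrolo[1,2-c][1,3,2]oxazaborole (20 mol%, from (R)-diphenyl(pyrrolidin-2-yl)methanol and tri-o-tolylboroxine), HNTf2 (18 mol%), CH2Cl2, −78 → −40 °C, slow addition of 9; then TFA, CH2Cl2, 0 °C
Reagents that add atoms: none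
Why: The N-protonated oxazaborolidine binds the formyl oxygen of 6 (s-trans enal, formyl C–H···O contact to the ring oxygen), and 9 adds in a concerted but asynchronous [4+2] in which its acetoxy-bearing terminus bonds to the enal methylene (C5–C6) ahead of C3–C4. The closest known reaction type is the oxazaborolidinium-catalysed enantioselective Diels–Alder reaction of 2-substituted acroleins with silyloxy dienes. The six-membered carbocycle, the only ring of the target, is closed by this intermolecular cycloaddition, and trifluoroacetic acid then cleaves the silyl enol ether of 10 and expels methanol to give the enone. C4 (R) is set by the catalyst, whose phenyl group shields one face of the bound enal; C6 (S) is set relative to C4 by the formyl-endo transition state, which places formyl cis to the outward acetoxy group of the (1Z)-diene. The step needs regio-, endo- and enantiofacial selectivity: the first is secured by the methoxy and silyloxy groups, which both push electron density onto the acetoxy-bearing terminus; the second by the boron-bound formyl group lying under the diene with no bridging atom to oppose it; the third by the two-point binding of the 2-alkylacrolein. The tert-butyldimethylsilyl group is preferred to trimethylsilyl so that silyl transfer to triflimide, and the racemic pathway it would open, is held back.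

Step 7
Reactants: 11 (4R,6S)-6-acetoxy-4-formyl-4-(heptadec-10-yn-1-yl)cyclohex-2-en-1-one
Product: 12 (1S,5R)-5-(formyloxy)-5-(heptadec-10-yn-1-yl)-2-oxocyclohex-3-en-1-yl acetate
Conditions: m-CPBA (1.5 equiv), Na2HPO4, CH2Cl2, 0 °C → rt
Reagents that add atoms: 3-chloroperoxybenzoic acid, OOC(=O)c1cccc(Cl)c1
Why: Baeyer–Villiger oxidation, in which the fully substituted allylic carbon C4 should migrate to oxygen in preference to hydride and with retention, so the C4 configuration from step 6 is carried over, while the electron-poor enone alkene and the alkyne are slow toward the electrophilic peracid and the buffer protects the tertiary allylic formate.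

Step 8
Reactants: 12 (1S,5R)-5-(formyloxy)-5-(heptadec-10-yn-1-yl)-2-oxocyclohex-3-en-1-yl acetate
Product: 13 (4R,6S)-4-(heptadec-10-yn-1-yl)-4,6-dihydroxycyclohex-2-en-1-one
Conditions: K2CO3 (0.2 equiv), degassed MeOH, 0 °C, short reaction time; pH 7 buffer quench
Reagents that add atoms: none
Why: Carbonate-catalysed transesterification (methanolysis) should remove the formate and the ketone-activated acetate at 0 °C; C4 carries no hydrogen and C6 can be disturbed only through enolisation, which brief exposure at low temperature is meant to avoid.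

Step 9
Reactants: 13 (4R,6S)-4-(heptadec-10-yn-1-yl)-4,6-dihydroxycyclohex-2-en-1-one
Product: 14 (4R,6S)-4-[(10Z)-heptadec-10-en-1-yl]-4,6-dihydroxycyclohex-2-en-1-one
Conditions: H2 (1 atm), Pd/CaCO3 poisoned with Pb(OAc)2, quinoline, EtOAc, rt, stopped after 1 equiv H2
Reagents that add atoms: none
Why: Lindlar semihydrogenation delivers one equivalent of hydrogen syn to the alkyne on lead-poisoned palladium to give the Z-alkene, the alkyne being reduced well before the conjugated enone alkene, and no stereocentre is affected.

**Compound list**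

1 | 11-bromoundecan-1-ol | OCCCCCCCCCCCBr | starting material
2 | oct-1-yne | C#CCCCCCC | starting material
3 | oct-1-ynyllithium | [Li]C#CCCCCCC | intermediate
4 | nonadec-12-yn-1-ol | OCCCCCCCCCCCC#CCCCCCC | intermediate
5 | nonadec-12-ynal | O=CCCCCCCCCCCC#CCCCCCC | intermediate
6 | 2-methylidenenonadec-12-ynal | C=C(C=O)CCCCCCCCCC#CCCCCCC | intermediate
7 | (E)-1-methoxy-3-(trimethylsilyloxy)buta-1,3-diene | CO/C=C/C(=C)O[Si](C)(C)C | starting material
8 | (E)-4-methoxy-2-oxobut-3-en-1-yl acetate | CO/C=C/C(=O)COC(C)=O | intermediate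
9 | (1Z,3E)-2-(tert-butyldimethylsilyloxy)-4-methoxybuta-1,3-dien-1-yl acetate | CO/C=C/C(O[Si](C)(C)C(C)(C)C)=C/OC(C)=O | intermediate
10 | (1S,4S,5R)-2-(tert-butyldimethylsilyloxy)-5-formyl-5-(heptadec-10-yn-1-yl)-4-methoxycyclohex-2-en-1-yl acetate | CCCCCCC#CCCCCCCCCC[C@]1(C=O)[C@@H](OC)C=C(O[Si](C)(C)C(C)(C)C)[C@@H](OC(C)=O)C1 | intermediate
11 | (4R,6S)-6-acetoxy-4-formyl-4-(heptadec-10-yn-1-yl)cyclohex-2-en-1-one | CCCCCCC#CCCCCCCCCC[C@]1(C=O)C=CC(=O)[C@@H](OC(C)=O)C1 | intermediate
12 | (1S,5R)-5-(formyloxy)-5-(heptadec-10-yn-1-yl)-2-oxocyclohex-3-en-1-yl acetate | CCCCCCC#CCCCCCCCCC[C@]1(OC=O)C=CC(=O)[C@@H](OC(C)=O)C1 | intermediate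
13 | (4R,6S)-4-(heptadec-10-yn-1-yl)-4,6-dihydroxycyclohex-2-en-1-one | CCCCCCC#CCCCCCCCCC[C@]1(O)C=CC(=O)[C@@H](O)C1 | intermediate
14 | (4R,6S)-4-[(10Z)-heptadec-10-en-1-yl]-4,6-dihydroxycyclohex-2-en-1-one | CCCCCC/C=C\CCCCCCCCC[C@]1(O)C=CC(=O)[C@@H](O)C1 | target

**Step count**

Total: 9 steps. Longest linear sequence: 7 steps (1, 2, 3, 6, 7, 8, 9); the diene arm (steps 4, 5) joins at step 6.

**Steps most likely to fail**

1. Step 6. The strongly acidic catalyst may protodesilylate the diene, or silyl transfer to triflimide may start a silyl-cation-catalysed, stepwise conjugate addition–ring closure that is racemic and erodes the endo preference. The fallback leaves Lewis acid catalysis for hydrogen-bond catalysis with a more reactive 1-amino diene. It sets out from 8: dimethylamine (1 equiv, THF, −20 °C) should exchange the methoxy group by addition–elimination to give (E)-4-(dimethylamino)-2-oxobut-3-en-1-yl acetate F1. TBSOTf/Et3N should then give (1Z,3E)-2-(tert-butyldimethylsilyloxy)-4-(dimethylamino)buta-1,3-dien-1-yl acetate F2. F2 and 6 would be combined in toluene at −78 °C with 20 mol% of a TADDOL (2,2-dimethyl-α,α,α′,α′-tetra(1-naphthyl)-1,3-dioxolane-4,5-dimethanol, the enantiomer that leads to the 4R series) to give (1S,4S,5R)-2-(tert-butyldimethylsilyloxy)-4-(dimethylamino)-5-formyl-5-(heptadec-10-yn-1-yl)cyclohex-2-en-1-yl acetate F3. HF in MeCN then removes the silyl group and dimethylamine, and the route is rejoined at 11.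

2. Step 7. Hydride may migrate in place of the tertiary carbon in the peracid adduct, so that the formyl group is oxidised to the carboxylic acid, or the electron-poor migrating carbon may make the rearrangement too slow. The fallback is a carboxy-inversion sequence that starts from that acid. It sets out from 11: Pinnick oxidation (NaClO2, NaH2PO4, 2-methylbut-2-ene, t-BuOH/H2O) should give (1R,5S)-5-acetoxy-1-(heptadec-10-yn-1-yl)-4-oxocyclohex-2-ene-1-carboxylic acid F4. DCC and m-CPBA (CH2Cl2, 0 °C) would convert it into (1R,5S)-5-acetoxy-1-(heptadec-10-yn-1-yl)-4-oxocyclohex-2-ene-1-carbonyl 3-chlorobenzoyl peroxide F5. Warming in MeCN should bring about the carboxy-inversion rearrangement, in which the tertiary carbon moves to oxygen with retention, to give the mixed carbonate (1S,5R)-5-{[(3-chlorobenzoyl)oxy]carbonyloxy}-5-(heptadec-10-yn-1-yl)-2-oxocyclohex-3-en-1-yl acetate F6. K2CO3/MeOH at 0 °C cleaves the carbonate and the acetate, and the route is rejoined at 13.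

3. Step 8. The α-hydroxy ketone may enolise in basic methanol, which would epimerise C6 or shift the ketol. The fallback replaces base-mediated ester cleavage by reduction and chemoselective re-oxidation. It sets out from 12: i-Bu2AlH (excess, CH2Cl2, −78 °C) should reduce the ketone 1,2 and cleave both esters to give (1R,5S)-1-(heptadec-10-yn-1-yl)cyclohex-2-ene-1,4,5-triol F7, as a mixture at the new carbinol carbon C4 that is of no consequence. MnO2 in CH2Cl2 at rt should oxidise only the secondary allylic hydroxyl, and the route is rejoined at 13.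

**Further compounds**

F1 | step 6 | (E)-4-(dimethylamino)-2-oxobut-3-en-1-yl acetate | CN(C)/C=C/C(=O)COC(C)=O
F2 | step 6 | (1Z,3E)-2-(tert-butyldimethylsilyloxy)-4-(dimethylamino)buta-1,3-dien-1-yl acetate | CN(C)/C=C/C(O[Si](C)(C)C(C)(C)C)=C/OC(C)=O
F3 | step 6 | (1S,4S,5R)-2-(tert-butyldimethylsilyloxy)-4-(dimethylamino)-5-formyl-5-(heptadec-10-yn-1-yl)cyclohex-2-en-1-yl acetate | CCCCCCC#CCCCCCCCCC[C@]1(C=O)[C@@H](N(C)C)C=C(O[Si](C)(C)C(C)(C)C)[C@@H](OC(C)=O)C1
F4 | step 7 | (1R,5S)-5-acetoxy-1-(heptadec-10-yn-1-yl)-4-oxocyclohex-2-ene-1-carboxylic acid | CCCCCCC#CCCCCCCCCC[C@]1(C(=O)O)C=CC(=O)[C@@H](OC(C)=O)C1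
F5 | step 7 | (1R,5S)-5-acetoxy-1-(heptadec-10-yn-1-yl)-4-oxocyclohex-2-ene-1-carbonyl 3-chlorobenzoyl peroxide | CCCCCCC#CCCCCCCCCC[C@]1(C(=O)OOC(=O)c2cccc(Cl)c2)C=CC(=O)[C@@H](OC(C)=O)C1
F6 | step 7 | (1S,5R)-5-{[(3-chlorobenzoyl)oxy]carbonyloxy}-5-(heptadec-10-yn-1-yl)-2-oxocyclohex-3-en-1-yl acetate | CCCCCCC#CCCCCCCCCC[C@]1(OC(=O)OC(=O)c2cccc(Cl)c2)C=CC(=O)[C@@H](OC(C)=O)C1
F7 | step 8 | (1R,5S)-1-(heptadec-10-yn-1-yl)cyclohex-2-ene-1,4,5-triol (C4 epimers) | CCCCCCC#CCCCCCCCCC[C@]1(O)C=CC(O)[C@@H](O)C1
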